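**Retrosynthetic overview**
1. The route rests on the C3(OH)–C4(=O) pair of the pyranone ring (ring C). Both carbons sit at carbonyl oxidation level, so the C3–C4 bond joins two like-polarised centres; a nitro group on C3 provides the carbanion and is later exchanged for the C3 oxygen.
2. Ring C, the only ring made, is cut at O1–C2 and C3–C4. This gives salicylaldehyde 4 (ring A plus C4) and nitrostyrene 9 (ring B plus C2 and C3), joined by an oxa-Michael/Henry annulation to 3-nitro-2H-chromene 12.
3. Aldehyde 4 comes from 2,4,6-trihydroxybenzaldehyde by C-prenylation and 4,6-bis-MOM protection. Nitrostyrene 9 comes from 4-hydroxybenzaldehyde by C-prenylation, MOM protection and Henry condensation.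
4. After ring closure, alkaline hydrogen peroxide turns the nitroalkene into the 3-hydroxy-4-one (ring C becomes aromatic), and dilute acid removes the three MOM groups.

Key step: step 6

Remark: the target has no stereocentre and no stereogenic double bond, so there is no enantiomer to select. The one stereocentre made on the way (C2 of the chromene) is carried as the racemate and is removed when ring C is aromatised in step 7. Prenyl = 3-methylbut-2-en-1-yl; MOM = methoxymethyl.

**Route**

Step 1
Reactants: 1 2,4,6-trihydroxybenzaldehyde; 2 prenyl bromide (1-bromo-3-methylbut-2-ene)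
Product: 3 2,4,6-trihydroxy-3-prenylbenzaldehyde
Conditions: 2 (1.0 equiv), 10% aq KOH, 0 °C → rt
Reagents that add atoms: none
Why: C-alkylation of the phloroglucinol polyphenoxide in water favours attack through carbon on the soft allylic bromide, the two open ring positions are equivalent by symmetry, and limiting the bromide to one equivalent should hold back a second prenylation.

Step 2
Reactants: 3 2,4,6-trihydroxy-3-prenylbenzaldehyde
Product: 4 2-hydroxy-4,6-bis(methoxymethoxy)-3-prenylbenzaldehyde
Conditions: MOMCl (2.1 equiv), i-Pr2NEt (2.5 equiv), CH2Cl2, 0 °C → rt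
Reagents that add atoms: chloromethyl methyl ether, COCCl
Why: Williamson-type O-alkylation with MOMCl should take the unchelated 4-OH first and then the 6-OH, which is flanked only by a ring hydrogen, whereas the 2-OH is hydrogen-bonded to the formyl group and shielded by the prenyl methylene, so about two equivalents of reagent should leave that hydroxyl free.

Step 3
Reactants: 5 4-hydroxybenzaldehyde; 2 prenyl bromide
Product: 6 4-hydroxy-3-prenylbenzaldehyde
Conditions: 2 (1.0 equiv), 10% aq KOH, rt
Reagents that add atoms: none
Why: Phenoxide C-alkylation in water places the prenyl group ortho to the oxygen because the para position carries the formyl group; the O-prenyl ether by-product is neutral and is separated by base extraction.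

Step 4
Reactants: 6 4-hydroxy-3-prenylbenzaldehyde
Product: 7 4-(methoxymethoxy)-3-prenylbenzaldehyde
Conditions: MOMCl (1.3 equiv), i-Pr2NEt (1.6 equiv), CH2Cl2, 0 °C → rt
Reagents that add atoms: chloromethyl methyl ether, COCCl
Why: MOM ether formation (Williamson-type alkylation) on the only phenol masks it as a base-stable acetal for the amine and alkaline peroxide steps that follow.

Step 5
Reactants: 7 4-(methoxymethoxy)-3-prenylbenzaldehyde; 8 nitromethane
Product: 9 (E)-1-(methoxymethoxy)-4-(2-nitrovinyl)-2-prenylbenzene
Conditions: MeNO2 (solvent), NH4OAc (0.3 equiv), 90 °C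
Reagents that add atoms: none
Why: Henry (nitroaldol) condensation with dehydration in the same flask should give the conjugated nitroalkene as the thermodynamically favoured E isomer, and the buffered medium should spare the MOM acetal and the prenyl alkene.

Step 6
Reactants: 4 2-hydroxy-4,6-bis(methoxymethoxy)-3-prenylbenzaldehyde; 9 (E)-1-(methoxymethoxy)-4-(2-nitrovinyl)-2-prenylbenzene
Product: 12 racemic 5,7-bis(methoxymethoxy)-2-[4-(methoxymethoxy)-3-prenylphenyl]-3-nitro-8-prenyl-2H-chromene, via oxa-Michael nitro ether 10 (not isolated), via 3-nitrochroman-4-ol 11 (not isolated)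
Conditions: 9 (1.5 equiv), DABCO (0.5 equiv), 4 Å MS, MeCN (2 M), 60 °C
Reagents that add atoms: none
Why: DABCO deprotonates the single free phenol of 4 and the phenoxide adds to the β-carbon of nitroalkene 9 (oxa-Michael, O1–C2) to give the nitronate of 10; this nitronate attacks the neighbouring formyl carbon (Henry reaction, C3–C4) to give nitro alcohol 11, and base-mediated E1cB loss of water gives the conjugated nitroalkene 12. The closest known reaction type is the amine-catalysed tandem oxa-Michael/Henry condensation of salicylaldehydes with β-nitrostyrenes to 2-aryl-3-nitro-2H-chromenes. Ring C closes in the Henry step as a 6-exo-trig attack of the nitronate carbon on the aldehyde carbonyl. The C2 stereocentre forms without control, so 12 is racemic, which does not matter because C2 becomes sp2 in step 7; the C3 and C4 centres of 11 are lost on dehydration. The step needs regioselectivity for O1 and preference for cyclisation over base-induced oligomerisation of 9: the first is fixed because the hydroxyl between prenyl and formyl is the only unprotected phenol, which gives the 8-prenyl pattern, and the second is helped by the intramolecular Henry closure and the irreversible dehydration, which draw the reversible oxa-Michael adduct forward even though the aldehyde is hindered and electron-rich.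

Step 7
Reactants: 12 racemic 5,7-bis(methoxymethoxy)-2-[4-(methoxymethoxy)-3-prenylphenyl]-3-nitro-8-prenyl-2H-chromene
Product: 14 3-hydroxy-5,7-bis(methoxymethoxy)-2-[4-(methoxymethoxy)-3-prenylphenyl]-8-prenyl-4H-chromen-4-one, via nitro epoxide 13 (not isolated)
Conditions: 30% aq H2O2 (6 equiv), 2 M aq NaOH (3 equiv), MeOH–THF 1:1, 0 °C → rt
Reagents that add atoms: hydrogen peroxide, OO
Why: Weitz–Scheffer-type nucleophilic epoxidation, in which hydroperoxide adds to C4 of the nitroalkene and the nitronate closes to nitro epoxide 13, is followed by peroxide opening at C4 with loss of nitrite and Kornblum–DeLaMare-type collapse to the 3,4-dione level, whose enol is the aromatic 3-hydroxychromen-4-one (the known alkaline-peroxide conversion of 2-aryl-3-nitro-2H-chromenes into flavonols); the nucleophilic oxidant should leave the electron-rich prenyl alkenes and the MOM acetals alone, and no nitrile solvent is used so that no electrophilic peroxyimidic acid can form.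

Step 8
Reactants: 14 3-hydroxy-5,7-bis(methoxymethoxy)-2-[4-(methoxymethoxy)-3-prenylphenyl]-8-prenyl-4H-chromen-4-one
Product: 15 Broussoflavonol F (3,5,7-trihydroxy-2-(4-hydroxy-3-prenylphenyl)-8-prenyl-4H-chromen-4-one)
Conditions: 3 M aq HCl, MeOH–THF, 45 °C, stopped at full conversion
Reagents that add atoms: none
Why: Acid-catalysed acetal exchange transfers the three MOM groups to methanol, and the moderate temperature and short reaction time are chosen to limit acid-catalysed cyclisation of the ortho-prenyl phenols to dimethylchromans.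

**Compound list**
1 | 2,4,6-trihydroxybenzaldehyde | O=Cc1c(O)cc(O)cc1O | starting material
2 | prenyl bromide (1-bromo-3-methylbut-2-ene) | CC(C)=CCBr | starting material
3 | 2,4,6-trihydroxy-3-prenylbenzaldehyde | CC(C)=CCc1c(O)cc(O)c(C=O)c1O | intermediate
4 | 2-hydroxy-4,6-bis(methoxymethoxy)-3-prenylbenzaldehyde | CC(C)=CCc1c(O)c(C=O)c(OCOC)cc1OCOC | intermediate
5 | 4-hydroxybenzaldehyde | O=Cc1ccc(O)cc1 | starting material
6 | 4-hydroxy-3-prenylbenzaldehyde | CC(C)=CCc1cc(C=O)ccc1O | intermediate
7 | 4-(methoxymethoxy)-3-prenylbenzaldehyde | CC(C)=CCc1cc(C=O)ccc1OCOC | intermediate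
8 | nitromethane | C[N+](=O)[O-] | starting material
9 | (E)-1-(methoxymethoxy)-4-(2-nitrovinyl)-2-prenylbenzene | CC(C)=CCc1cc(/C=C/[N+](=O)[O-])ccc1OCOC | intermediate
10 | racemic 2-{1-[4-(methoxymethoxy)-3-prenylphenyl]-2-nitroethoxy}-4,6-bis(methoxymethoxy)-3-prenylbenzaldehyde (oxa-Michael adduct, present as its nitronate, not isolated) | CC(C)=CCc1c(OC(C[N+](=O)[O-])c2ccc(OCOC)c(CC=C(C)C)c2)c(C=O)c(OCOC)cc1OCOC | intermediate
11 | 5,7-bis(methoxymethoxy)-2-[4-(methoxymethoxy)-3-prenylphenyl]-3-nitro-8-prenylchroman-4-ol (racemic, diastereomer mixture, not isolated) | CC(C)=CCc1cc(C2Oc3c(CC=C(C)C)c(OCOC)cc(OCOC)c3C(O)C2[N+](=O)[O-])ccc1OCOC | intermediate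
12 | racemic 5,7-bis(methoxymethoxy)-2-[4-(methoxymethoxy)-3-prenylphenyl]-3-nitro-8-prenyl-2H-chromene | CC(C)=CCc1cc(C2Oc3c(CC=C(C)C)c(OCOC)cc(OCOC)c3C=C2[N+](=O)[O-])ccc1OCOC | intermediate
13 | racemic 3,4-epoxy-5,7-bis(methoxymethoxy)-2-[4-(methoxymethoxy)-3-prenylphenyl]-3-nitro-8-prenylchromane (nitro epoxide, relative configuration not defined, not isolated) | CC(C)=CCc1cc(C2Oc3c(CC=C(C)C)c(OCOC)cc(OCOC)c3C4OC24[N+](=O)[O-])ccc1OCOC | intermediate
14 | 3-hydroxy-5,7-bis(methoxymethoxy)-2-[4-(methoxymethoxy)-3-prenylphenyl]-8-prenyl-4H-chromen-4-one | CC(C)=CCc1cc(-c2oc3c(CC=C(C)C)c(OCOC)cc(OCOC)c3c(=O)c2O)ccc1OCOC | intermediate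
15 | Broussoflavonol F (3,5,7-trihydroxy-2-(4-hydroxy-3-prenylphenyl)-8-prenyl-4H-chromen-4-one) | CC(C)=CCc1cc(-c2oc3c(CC=C(C)C)c(O)cc(O)c3c(=O)c2O)ccc1O | target

**Totals**
Total step count: 8. Longest linear sequence: 6 (steps 3, 4, 5, 6, 7, 8).

**Steps most likely to fail**

Step 6. The oxa-Michael addition of the chelated phenol, crowded by the neighbouring prenyl group, to an electron-rich nitroalkene may be slow and may revert, so that amine-induced oligomerisation of the nitrostyrene takes over. The fallback removes the prenyl group from the annulating phenol and installs it at C8 after ring C is built. It sets out from 1 and 9 and comes back to the route at 15. Compound 1 would be mono-protected at the unchelated hydroxyl (MOMCl 1.0 equiv, i-Pr2NEt, CH2Cl2, 0 °C) to give 2,6-dihydroxy-4-(methoxymethoxy)benzaldehyde F1. One of its two equivalent chelated hydroxyls would be O-alkylated with 2 (K2CO3, acetone) to give 2-hydroxy-4-(methoxymethoxy)-6-(prenyloxy)benzaldehyde F2. Annulation of F2 with 9 under the conditions of step 6, now through an unhindered phenol, should give racemic 7-(methoxymethoxy)-2-[4-(methoxymethoxy)-3-prenylphenyl]-3-nitro-5-(prenyloxy)-2H-chromene F3. Alkaline hydrogen peroxide as in step 7 should convert this into 3-hydroxy-7-(methoxymethoxy)-2-[4-(methoxymethoxy)-3-prenylphenyl]-5-(prenyloxy)-4H-chromen-4-one F4. A europium(III)-catalysed para-Claisen–Cope shift of the 5-O-prenyl group (Eu(fod)3, NaHCO3, PhCl, 85 °C) should then move the prenyl unit to C8 and give 3,5-dihydroxy-7-(methoxymethoxy)-2-[4-(methoxymethoxy)-3-prenylphenyl]-8-prenyl-4H-chromen-4-one F5. Acid as in step 8 would remove the two remaining MOM groups to give 15.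

Step 7. Hydroxide may open or isomerise the nitrochromene (retro-oxa-Michael, shift to the 4H-chromene) before epoxidation, the sequence may stall at the epoxide or hydroxy ketone level, or the flavonol may be degraded by prolonged alkaline peroxide. The fallback separates the three events under hydroxide-free conditions. It sets out from 12 and comes back at 14. Anhydrous nucleophilic epoxidation (t-BuOOH, DBU, THF, −20 → 0 °C) would give nitro epoxide 13, which would be isolated this time. Opening at C4 by water under buffered conditions (THF–H2O, NaHCO3) with loss of nitrite should give racemic 4-hydroxy-5,7-bis(methoxymethoxy)-2-[4-(methoxymethoxy)-3-prenylphenyl]-8-prenylchroman-3-one F6. Dess–Martin oxidation (NaHCO3, CH2Cl2) would give 5,7-bis(methoxymethoxy)-2-[4-(methoxymethoxy)-3-prenylphenyl]-8-prenylchromane-3,4-dione F7, which enolises to 14.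

Step 2. The second MOM transfer may lose regiocontrol and acetalise the 2-OH next to the prenyl group instead of the 6-OH, or over-protection may occur; the wrong isomer would lead to the 6-prenyl series. The fallback fixes the regiochemistry by construction. It sets out from 1 and comes back at 4. Bis-protection of 1 (MOMCl 2.1 equiv, i-Pr2NEt, CH2Cl2) leaves one of the two equivalent chelated hydroxyls free and gives 2-hydroxy-4,6-bis(methoxymethoxy)benzaldehyde F8. O-Allylation (allyl bromide, K2CO3, DMF) gives 2-(allyloxy)-4,6-bis(methoxymethoxy)benzaldehyde F9. Thermal aromatic Claisen rearrangement (N,N-diethylaniline, 190 °C) can only deliver the allyl group to the single open ortho position and gives 3-allyl-2-hydroxy-4,6-bis(methoxymethoxy)benzaldehyde F10. Olefin cross-metathesis with 2-methyl-2-butene (Grubbs second-generation catalyst, CH2Cl2, 40 °C) converts the allyl into the prenyl group and gives 4.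

**Further compounds**
F1 | step 6 | 2,6-dihydroxy-4-(methoxymethoxy)benzaldehyde | O=Cc1c(O)cc(OCOC)cc1O
F2 | step 6 | 2-hydroxy-4-(methoxymethoxy)-6-(prenyloxy)benzaldehyde | CC(C)=CCOc1cc(OCOC)cc(O)c1C=O
F3 | step 6 | racemic 7-(methoxymethoxy)-2-[4-(methoxymethoxy)-3-prenylphenyl]-3-nitro-5-(prenyloxy)-2H-chromene | CC(C)=CCOc1cc(OCOC)cc2OC(c3ccc(OCOC)c(CC=C(C)C)c3)C([N+](=O)[O-])=Cc12
F4 | step 6 | 3-hydroxy-7-(methoxymethoxy)-2-[4-(methoxymethoxy)-3-prenylphenyl]-5-(prenyloxy)-4H-chromen-4-one | CC(C)=CCOc1cc(OCOC)cc2oc(-c3ccc(OCOC)c(CC=C(C)C)c3)c(O)c(=O)c12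
F5 | step 6 | 3,5-dihydroxy-7-(methoxymethoxy)-2-[4-(methoxymethoxy)-3-prenylphenyl]-8-prenyl-4H-chromen-4-one | CC(C)=CCc1cc(-c2oc3c(CC=C(C)C)c(OCOC)cc(O)c3c(=O)c2O)ccc1OCOC
F6 | step 7 | racemic 4-hydroxy-5,7-bis(methoxymethoxy)-2-[4-(methoxymethoxy)-3-prenylphenyl]-8-prenylchroman-3-one | CC(C)=CCc1cc(C2Oc3c(CC=C(C)C)c(OCOC)cc(OCOC)c3C(O)C2=O)ccc1OCOC
F7 | step 7 | racemic 5,7-bis(methoxymethoxy)-2-[4-(methoxymethoxy)-3-prenylphenyl]-8-prenylchromane-3,4-dione | CC(C)=CCc1cc(C2Oc3c(CC=C(C)C)c(OCOC)cc(OCOC)c3C(=O)C2=O)ccc1OCOC
F8 | step 2 | 2-hydroxy-4,6-bis(methoxymethoxy)benzaldehyde | O=Cc1c(O)cc(OCOC)cc1OCOC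
F9 | step 2 | 2-(allyloxy)-4,6-bis(methoxymethoxy)benzaldehyde | C=CCOc1cc(OCOC)cc(OCOC)c1C=O
F10 | step 2 | 3-allyl-2-hydroxy-4,6-bis(methoxymethoxy)benzaldehyde | C=CCc1c(O)c(C=O)c(OCOC)cc1OCOC
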